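Amounts in these flasks can be counted in laps of the catalyst.

    partner + catalyst intermediate A → catalyst intermediate B (k1 = 2000 L mol⁻¹ s⁻¹)
    catalyst intermediate B → free catalyst + target (k2 = 24 s⁻¹)
    partner ⇌ dormant form (K3 = 0.54, k3 = 0.023 s⁻¹)
    substrate + free catalyst → catalyst intermediate A (k4 = 6500 L mol⁻¹ s⁻¹)

common to all: substrate 0.20 mM; free catalyst 22 µM; time 20 s

|  | partner |
|---|---|
| alpha | 0.120 mM |
| delta | 0.360 mM |

- which of these there is most of at the end, counted by the substrate in it, alpha (catalyst intermediate B / catalyst intermediate A / target / substrate)
- which of these there is most of at the end, counted by the substrate in it, delta (catalyst intermediate B / catalyst intermediate A / target / substrate)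
- the largest of these amounts at the end, in percent of the substrate charged, alpha
- the largest of these amounts at the end, in percent of the substrate charged, delta

I took the lap time, 4.98 s for alpha at its charge: the time one catalyst takes to go once round, the sum of the three waits, each the inverse of its step's rate per catalyst. Each lap makes one target, and the catalyst is 11.0 % of the substrate charge.

In alpha, substrate and partner fall from their charges, so later laps are longer. I capped the second half of the time with partner falling by the dormant form alone, to 83.1 % of its charge:

Lap in the second half: 5.82 s
Target at most: 41.0 %
Substrate at least: 48.0 %

For the other side I put partner low, at what the target ceiling leaves, shared out at equilibrium, 20.6 % of its charge, and I counted steady laps from the start, with no lag, so this side is an estimate and not a proof: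

Long lap: 21.9 s
Target, low estimate: 10.0 %
Share of the catalyst waiting as catalyst intermediate A at the end, low estimate: 71.7 %
Substrate, high estimate: 82.1 %

So in alpha the substrate floor stood higher than the target ceiling, and substrate had to lead. For delta the lap is 2.20 s and the ceiling 100 %, which told me nothing, so my hand stopped there.

The forecast, with the words “Treat it as a catalytic cycle”, said substrate at 63 % for alpha, inside my bracket, and target at 62 % for delta.

The flasks gave substrate at 63.3 % in alpha, with target at 26.8 %, and target at 62.1 % in delta. At 20.0 s alpha held 89.6 % of its catalyst as catalyst intermediate A, the resting state, more than the 10.0 % free. Delta held less there, 56.0 %, with 43.2 % free. Delta's target moved 6 points at 19.0 µM or 25.4 µM of free catalyst, or at a reading time of 17.2 s or 23.1 s, the other settings held.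

With 0.048 mM of partner in the alpha recipe, the lap is 11.2 s, so target is at most 19.6 %. That flask gave 11.4 %, below the ceiling.

The constants used here are assumed; the result is computed.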